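## Analysis of the target

Target 18 is a 2,4-dihydroxybenzoic acid whose ring carbon C6 carries an unbranched thirteen-carbon chain. C1' is the benzylic methylene, C2' and C12' are acetylated secondary carbinol carbons, C3' to C11' are nine methylenes and C13' is a methyl group. Both stereocentres are R and nine methylenes lie between them, so neither can steer the other; each needs an external source of chirality, or both must come from one selection. The sensitive groups are the salicylic-type acid, which decarboxylates under hot acid, the electron-rich resorcinol ring, and two base-labile acetates. Loss of the C2' acetate would let the hydroxy acid close to a 3,4-dihydroisocoumarin. The difficulties are therefore two remote carbinol centres on a chain without handles, a 1,2,3,5-substituted arene with the carboxyl between chain and phenol, and an end game that frees the acid and phenols under neutral conditions. The strategy rests on a hidden symmetry of C1' to C13'. C2' is R with the terminal carbon C1' ranking above the inner chain, whereas C12' is R with the inner chain ranking above the terminal carbon C13'. Seen from the chain ends the two centres are therefore mirror images, and with oxygen on both C1' and C13' the skeleton would be meso, with a mirror plane through C7'. The chain thus maps onto the meso isomer of diepoxide 4, with aryl delivered to C1' and hydride to C13'.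

## Retrosynthetic reasoning

18 is traced to acid 17 by cutting the two O–benzyl bonds. Hydrogenolysis is neutral, so acetates and the acid survive, and the benzyl ethers can be carried from the purchased arene 8.

17 is traced through aldehyde 16 to diacetate 14 by cutting the bond between ring C1 and the carboxyl carbon. This leaves an aryl group that is symmetric about the chain, so the two positions ortho to the chain are equivalent. The forward formylation must go ortho to the chain and not between the two ether oxygens; a chlorite oxidation then gives the acid. Both hydroxyls must already be acetylated, as in 14.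

14 is traced through diol 13 and sulfonate 12 to triol 11 and its acetonide 10. The acetyl C–O bonds are cut first, then C13' is given back its oxygen. Forward, the primary hydroxyl of 11 is sulfonylated selectively and displaced by hydride. The C12'–O bond is never touched; its descriptor changes from S to R only because methyl ranks below the chain.

10 is traced to epoxide 7 and aryl bromide 8 (as Grignard reagent 9) by cutting the aryl–C1' bond. It is the only C–C bond joining arene and chain, and the unsubstituted oxirane carbon is the natural electrophile for an arylcopper. The C2' oxygen and configuration come unchanged from the oxirane.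

7 is traced through epoxy diol 6 to diepoxide 4 and water 5. The diol of 6 is itself a hydrolysed oxirane, and restoring it gives the meso isomer of 4. Forward, a chiral catalyst must hydrolyse only the S-configured end, which fixes both stereocentres and makes the two chain ends different in one operation.

4 is traced to diene 3, and 3 to dibromide 1 and two equivalents of allyl Grignard reagent 2, by cutting C3'–C4' and C10'–C11'. A symmetric double coupling followed by double epoxidation reaches the key precursor in two steps.

## Alternatives that were turned down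

Alternative 1: The disconnection cuts ring C6–C1', ring C1–carboxyl and the carboxyl O–C2' bond at once. The three pieces are 3,5-bis(benzyloxy)-2-(trimethylsilyl)phenyl triflate A2, the alkyne (R)-tridec-12-yn-2-yl acetate A3 and carbon dioxide A4. Forward, (IPr)CuCl (monovalent copper, IPr = 1,3-bis(2,6-diisopropylphenyl)imidazol-2-ylidene) with CsF and Cs2CO3 would add the copper acetylide of A3 to the aryne from A2. The resulting arylcopper would take up A4, and the carboxylate would close onto the alkyne to give isocoumarin A1.
- For: three bonds and a ring form in one step, the route is convergent, and aryne polarisation places the carboxyl next to an ether oxygen. On bond count and arene regiochemistry it is stronger than the chosen route.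
- Against: in A1 the carbon that must become C2' is an sp2 enol-lactone carbon, so that stereocentre would have to be created later by an enantioselective reduction of the lactone double bond. The lactone must then be opened and the C2' oxygen acetylated while the acid stays free, against the tendency to reclose. Closure in the 5-exo sense competes, A2 takes several steps to make, and C12' in A3 needs its own source of chirality.
- Comparison: the chosen strategy sets both centres in one catalytic event and never passes through a lactone.

Alternative 2: The disconnection cuts ring bonds C1–C2 and C5–C6, so the arene is built last. The partners are the ynoate benzyl (5R,15R)-5,15-diacetoxyhexadec-2-ynoate A6 and the diene 5,5-dimethyl-1,3-bis(trimethylsilyloxy)cyclohexa-1,3-diene A7. Forward, neat heating gives a bridged [4+2] adduct that loses its dimethyl-substituted two-carbon bridge in an Alder–Rickert fragmentation. Work-up removes the silyl groups and gives benzyl ester A5, one hydrogenolysis from 18.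
- For: the ring substitution pattern follows from the polarisation of both partners and is unambiguous, which is stronger than the chosen route, whose formylation relies on a positional preference. The carboxyl arrives as a benzyl ester and the acetates are already in place.
- Against: A6 must be made with both stereocentres installed separately, and its synthesis is no shorter than steps 1 to 9 here. A β-alkyl ynoate is a sluggish dienophile, and the heat needed invites elimination of the acetate β to the acidic propargylic methylene or isomerisation to an allenoate.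
- Comparison: the chosen strategy offers one stereo-defining step and mild conditions throughout.

Alternative 3: The disconnection cuts ring bond C1–C6, tracing the whole arene to the open-chain precursor 6-[(6R,16R)-6,16-bis(tert-butyldimethylsilyloxy)-2,4-dioxoheptadecyl]-2,2-dimethyl-4H-1,3-dioxin-4-one A9. Forward, an amine base and then mild acid would make dioxinone C5 add to the distal ketone; dehydration then gives benzodioxinone A8.
- For: the conditions are mild, the ring regiochemistry is fixed by chain folding, and the carboxyl carbon is present from the start. On arene regiocontrol it is again stronger than the chosen route.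
- Against: the C2' silyl ether is β to the ketone that becomes ring C6, so E1cB elimination threatens under the base that starts the aldol. A9 needs a multistep assembly with both centres made separately. Opening the benzodioxinone to a free acid needs hydroxide or alkoxide, which the acetates would not survive, so the protecting-group exchange and the unmasking work against each other.
- Comparison: the chosen route carries the final acetates from step 9 and ends with a neutral hydrogenolysis.

Key step: step 3

Remark: the (R,R) enantiomer of (salen)Co(OAc) is taken as the one that hydrolyses (S)-2-alkyloxiranes and leaves the (R) antipodes, as with simple 1,2-epoxyalkanes. The sense should be confirmed on 13 by Mosher ester analysis before material is committed.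

Remark: 4 from peracid epoxidation is expected as equal parts of the meso and the racemic isomers, since the two alkenes cannot sense each other.

## Route

Step 1
Reactants: 1 1,7-dibromoheptane; 2 allylmagnesium bromide
Product: 3 trideca-1,12-diene
Conditions: 2 (2.6 equiv), Li2CuCl4 (3 mol%), THF, −10 °C to rt
Reagents that add atoms: none
Why: Copper-catalysed alkyl–allyl Grignard coupling (Kochi type) displaces both primary bromides; the allyl group is symmetric, so SN2 and SN2' delivery give the same product.

Step 2
Reactants: 3 trideca-1,12-diene
Product: 4 1,2:12,13-diepoxytridecane, mixture of the meso and the racemic isomers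
Conditions: mCPBA (2.4 equiv), NaHCO3, CH2Cl2, 0 °C to rt
Reagents that add atoms: mCPBA (3-chloroperoxybenzoic acid), OOC(=O)c1cccc(Cl)c1
Why: Prilezhaev epoxidation of both monosubstituted alkenes; the remote ends react independently, so no diastereoselection is expected and only the meso half is productive later.

Step 3
Reactants: 4 1,2:12,13-diepoxytridecane (isomer mixture); 5 water
Product: 6 (2S)-11-[(2R)-oxiran-2-yl]undecane-1,2-diol
Conditions: (R,R)-(salen)Co(OAc) (trivalent cobalt, salen = dianion of (1R,2R)-N,N'-bis(3,5-di-tert-butylsalicylidene)cyclohexane-1,2-diamine; 1 mol%), 5 (1.1 equiv), THF, 0 °C to rt; silica chromatography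
Reagents that add atoms: none
Why: This is a hydrolytic kinetic resolution of terminal epoxides, applied to a bis-epoxide so that the meso isomer is desymmetrised: one cobalt centre activates the oxirane oxygen as a Lewis acid and a second delivers hydroxide to the unsubstituted CH2, so the C–O bond at the stereocentre is never broken. The (R,R) catalyst accepts only (S)-alkyloxiranes, and the nine methylenes between the rings make each end behave as an independent 1,2-epoxyalkane, so in meso 4 only the S end opens. No ring is closed and no stereocentre is made from a prochiral atom; C2 of the diol (S) and the oxirane carbon (R) are both selected by the catalyst alone. The step needs enantiotopic-group selection (catalyst), terminal attack by water (sterics of a monosubstituted oxirane), and complete double hydrolysis of the (S,S) isomer, whose half-opened form is a diastereomer of 6; the slight excess of 5 over one equivalent serves the last point. Any enantiomer of 6 formed by a mismatched opening still carries an S oxirane and is hydrolysed on to the meso tetraol, which should raise the optical purity of 6 with conversion. The untouched (R,R)-diepoxide, 6 and the tetraols differ stepwise by two hydroxyl groups and should separate on silica.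

Step 4
Reactants: 6 (2S)-11-[(2R)-oxiran-2-yl]undecane-1,2-diol
Product: 7 (4S)-2,2-dimethyl-4-{9-[(2R)-oxiran-2-yl]nonyl}-1,3-dioxolane
Conditions: 2,2-dimethoxypropane, PPTS (cat.), CH2Cl2, rt
Reagents that add atoms: 2,2-dimethoxypropane, COC(C)(C)OC
Why: Transketalisation of the 1,2-diol under a weak pyridinium acid that a monoalkyl oxirane is expected to tolerate; it stops the diol from quenching the aryl nucleophile of step 5.

Step 5
Reactants: 7 (4S)-2,2-dimethyl-4-{9-[(2R)-oxiran-2-yl]nonyl}-1,3-dioxolane; 8 1-bromo-3,5-bis(benzyloxy)benzene
Product: 10 (2R)-1-[3,5-bis(benzyloxy)phenyl]-11-[(4S)-2,2-dimethyl-1,3-dioxolan-4-yl]undecan-2-ol, via 3,5-bis(benzyloxy)phenylmagnesium bromide 9 (not isolated)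
Conditions: 8, Mg, THF, reflux; then CuI (10 mol%), 7, THF, −30 to 0 °C; aq NH4Cl
Reagents that add atoms: none
Why: Copper-catalysed opening of a terminal epoxide by an aryl Grignard reagent; the arylcopper attacks the unsubstituted C1' in an SN2 sense, so the C2' oxygen keeps its R configuration, and benzyl ethers and acetonide are inert.

Step 6
Reactants: 10 (2R)-1-[3,5-bis(benzyloxy)phenyl]-11-[(4S)-2,2-dimethyl-1,3-dioxolan-4-yl]undecan-2-ol
Product: 11 (2S,12R)-13-[3,5-bis(benzyloxy)phenyl]tridecane-1,2,12-triol
Conditions: AcOH/H2O/THF (3:1:1), 45 °C
Reagents that add atoms: none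
Why: Acid hydrolysis of the isopropylidene acetal; benzyl ethers and the secondary alcohol are stable to warm aqueous acetic acid and no stereocentre is involved.

Step 7
Reactants: 11 (2S,12R)-13-[3,5-bis(benzyloxy)phenyl]tridecane-1,2,12-triol
Product: 12 (2S,12R)-13-[3,5-bis(benzyloxy)phenyl]-2,12-dihydroxytridecyl 4-methylbenzenesulfonate
Conditions: TsCl (1.05 equiv), Bu2SnO (2 mol%), Et3N, CH2Cl2, 0 °C to rt
Reagents that add atoms: 4-toluenesulfonyl chloride, Cc1ccc(cc1)S(Cl)(=O)=O
Why: Tin-catalysed regioselective sulfonylation; Bu2SnO forms a stannylene acetal only with the 1,2-diol and activates its primary oxygen, so both secondary hydroxyls should stay free.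

Step 8
Reactants: 12 (2S,12R)-13-[3,5-bis(benzyloxy)phenyl]-2,12-dihydroxytridecyl 4-methylbenzenesulfonate
Product: 13 (2R,12R)-1-[3,5-bis(benzyloxy)phenyl]tridecane-2,12-diol
Conditions: LiAlH4, THF, 0 °C to rt; Rochelle salt work-up
Reagents that add atoms: none
Why: Hydride displacement of a primary sulfonate, directly or through the 12',13'-oxirane closed by the neighbouring alkoxide and opened at its terminal carbon; either way the C12'–O bond is untouched and the descriptor becomes R only because methyl ranks below the chain.

Step 9
Reactants: 13 (2R,12R)-1-[3,5-bis(benzyloxy)phenyl]tridecane-2,12-diol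
Product: 14 (2R,12R)-1-[3,5-bis(benzyloxy)phenyl]tridecane-2,12-diyl diacetate
Conditions: Ac2O, pyridine, DMAP (cat.), CH2Cl2, rt
Reagents that add atoms: acetic anhydride, CC(=O)OC(C)=O
Why: DMAP-catalysed acylation of both secondary alcohols; it installs the final esters and masks the hydroxyls before the electrophilic formylation.

Step 10
Reactants: 14 (2R,12R)-1-[3,5-bis(benzyloxy)phenyl]tridecane-2,12-diyl diacetate
Product: 16 (2R,12R)-1-[3,5-bis(benzyloxy)-2-formylphenyl]tridecane-2,12-diyl diacetate, via aryl(dimethyl)iminium salt 15 (not isolated)
Conditions: POCl3, DMF, 0 to 60 °C; then aq NaOAc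
Reagents that add atoms: N,N-dimethylformamide, CN(C)C=O (formyl carbon); water, O (formyl oxygen)
Why: Vilsmeier–Haack formylation; the chloroiminium ion should attack the carbon ortho to the chain (para to one benzyloxy group, ortho to the other) in preference to C4 between two benzyloxy groups, as is usual for 5-alkylresorcinol diethers, and the two ortho positions are equivalent by symmetry.

Step 11
Reactants: 16 (2R,12R)-1-[3,5-bis(benzyloxy)-2-formylphenyl]tridecane-2,12-diyl diacetate
Product: 17 2,4-bis(benzyloxy)-6-[(2R,12R)-2,12-diacetoxytridecyl]benzoic acid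
Conditions: NaClO2, NaH2PO4, 2-methyl-2-butene (large excess), t-BuOH/THF/H2O, 0 °C to rt
Reagents that add atoms: sodium chlorite, [Na+].[O-]Cl=O
Why: Pinnick oxidation; chlorous acid adds to the aldehyde and fragments to the acid, the alkene scavenger traps HOCl before it can chlorinate the electron-rich ring, and the buffered medium spares acetates and benzyl ethers.

Step 12
Reactants: 17 2,4-bis(benzyloxy)-6-[(2R,12R)-2,12-diacetoxytridecyl]benzoic acid
Product: 18 2-[(2R,12R)-2,12-diacetoxytridecyl]-4,6-dihydroxybenzoic acid
Conditions: H2 (1 atm), 10% Pd/C, EtOAc, rt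
Reagents that add atoms: none
Why: Hydrogenolysis of the two aryl benzyl ethers under neutral conditions; acetates, the homobenzylic C2'–O bond and the acid are untouched, and no heat or acid is applied that could decarboxylate the product.

## Compound list

1 | 1,7-dibromoheptane | BrCCCCCCCBr | starting material
2 | allylmagnesium bromide | C=CC[Mg]Br | starting material
3 | trideca-1,12-diene | C=CCCCCCCCCCC=C | intermediate
4 | 1,2:12,13-diepoxytridecane [2,2'-(nonane-1,9-diyl)bis(oxirane)], mixture of meso and racemic isomers, productive meso (2R,12S) isomer drawn | C1O[C@H]1CCCCCCCCC[C@@H]1CO1 | intermediate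
5 | water | O | starting material
6 | (2S)-11-[(2R)-oxiran-2-yl]undecane-1,2-diol | OC[C@@H](O)CCCCCCCCC[C@@H]1CO1 | intermediate
7 | (4S)-2,2-dimethyl-4-{9-[(2R)-oxiran-2-yl]nonyl}-1,3-dioxolane | CC1(C)OC[C@@H](O1)CCCCCCCCC[C@@H]1CO1 | intermediate
8 | 1-bromo-3,5-bis(benzyloxy)benzene | Brc1cc(OCc2ccccc2)cc(OCc2ccccc2)c1 | starting material
9 | 3,5-bis(benzyloxy)phenylmagnesium bromide | Br[Mg]c1cc(OCc2ccccc2)cc(OCc2ccccc2)c1 | intermediate
10 | (2R)-1-[3,5-bis(benzyloxy)phenyl]-11-[(4S)-2,2-dimethyl-1,3-dioxolan-4-yl]undecan-2-ol | CC1(C)OC[C@@H](O1)CCCCCCCCC[C@@H](O)Cc1cc(OCc2ccccc2)cc(OCc2ccccc2)c1 | intermediate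
11 | (2S,12R)-13-[3,5-bis(benzyloxy)phenyl]tridecane-1,2,12-triol | OC[C@@H](O)CCCCCCCCC[C@@H](O)Cc1cc(OCc2ccccc2)cc(OCc2ccccc2)c1 | intermediate
12 | (2S,12R)-13-[3,5-bis(benzyloxy)phenyl]-2,12-dihydroxytridecyl 4-methylbenzenesulfonate | Cc1ccc(cc1)S(=O)(=O)OC[C@@H](O)CCCCCCCCC[C@@H](O)Cc1cc(OCc2ccccc2)cc(OCc2ccccc2)c1 | intermediate
13 | (2R,12R)-1-[3,5-bis(benzyloxy)phenyl]tridecane-2,12-diol | C[C@@H](O)CCCCCCCCC[C@@H](O)Cc1cc(OCc2ccccc2)cc(OCc2ccccc2)c1 | intermediate
14 | (2R,12R)-1-[3,5-bis(benzyloxy)phenyl]tridecane-2,12-diyl diacetate | CC(=O)O[C@H](CCCCCCCCC[C@@H](C)OC(C)=O)Cc1cc(OCc2ccccc2)cc(OCc2ccccc2)c1 | intermediate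
15 | {2,4-bis(benzyloxy)-6-[(2R,12R)-2,12-diacetoxytridecyl]benzylidene}dimethyliminium dichlorophosphate | CC(=O)O[C@H](CCCCCCCCC[C@@H](C)OC(C)=O)Cc1cc(OCc2ccccc2)cc(OCc2ccccc2)c1C=[N+](C)C.[O-]P(Cl)(Cl)=O | intermediate
16 | (2R,12R)-1-[3,5-bis(benzyloxy)-2-formylphenyl]tridecane-2,12-diyl diacetate | CC(=O)O[C@H](CCCCCCCCC[C@@H](C)OC(C)=O)Cc1cc(OCc2ccccc2)cc(OCc2ccccc2)c1C=O | intermediate
17 | 2,4-bis(benzyloxy)-6-[(2R,12R)-2,12-diacetoxytridecyl]benzoic acid | CC(=O)O[C@H](CCCCCCCCC[C@@H](C)OC(C)=O)Cc1cc(OCc2ccccc2)cc(OCc2ccccc2)c1C(=O)O | intermediate
18 | 2-[(2R,12R)-2,12-diacetoxytridecyl]-4,6-dihydroxybenzoic acid | CC(=O)O[C@H](CCCCCCCCC[C@@H](C)OC(C)=O)Cc1cc(O)cc(O)c1C(=O)O | target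

## Step count and least certain steps

Total step count: 12. Longest linear sequence: 12 steps, from 1 to 18; 8 is used as purchased.

Step 3 (key step). The most likely failures are incomplete discrimination between the oxirane ends and incomplete second hydrolysis in the (S,S) series. Both leave epoxy diols that are diastereomers of 6 with the stereocentres ten bonds apart, which chromatography is unlikely to remove. Too much water would in turn start slow opening of R ends, and reduction of the catalyst to divalent cobalt would stall the reaction. The step is also capped by statistics, since only the meso half of 4 can give 6.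

Fallback, from 3, returning at 7: one alkene of 3 is epoxidised with one equivalent of mCPBA to racemic 2-(undec-10-en-1-yl)oxirane F1. F1 is resolved with the same (R,R) catalyst and slightly less than half an equivalent of water, which should give (2S)-tridec-12-ene-1,2-diol F2. F2 is protected as (4S)-2,2-dimethyl-4-(undec-10-en-1-yl)-1,3-dioxolane F3 and epoxidised to (4S)-2,2-dimethyl-4-[9-(oxiran-2-yl)nonyl]-1,3-dioxolane F4, a pair of epimers at the oxirane. A second resolution with the (R,R) catalyst and slightly more than half an equivalent of water should hydrolyse the (S)-oxirane epimer and leave 7. Each centre is then secured in an ordinary two-component resolution whose purity can be tuned by conversion, at the cost of two more steps.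

Step 4. Acid-catalysed opening of the oxirane by released methanol, or oligomerisation through the free diol, may compete with ketal formation.

Fallback, from 6, returning at 11: the protection is omitted. 6 is added to at least 3.5 equivalents of 9 with CuI, so the diol travels as its bis-magnesium alkoxide while the oxirane is opened, and work-up should give triol 11 directly. No new compound is made.

Step 5. Opening of the oxirane by magnesium bromide to a bromohydrin, homocoupling of the aryl Grignard reagent, or attack at the internal carbon may erode the yield.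

Fallback, from 7 and 8, returning at 10: a nickel-catalysed cross-electrophile coupling with NiCl2(MeOCH2CH2OMe) (divalent nickel), 2,2'-bipyridine, NaI, Et3N·HCl and Mn powder in DMPU. Iodide opens the oxirane at C1' to (2R)-11-[(4S)-2,2-dimethyl-1,3-dioxolan-4-yl]-1-iodoundecan-2-ol F5 in the flask, and nickel joins this alkyl iodide to 8, with no organomagnesium reagent present.

Step 7. Sulfonylation may spill over to a secondary hydroxyl, or be slow enough that forcing it costs selectivity among the three hydroxyls.

Fallback, from 10, returning at 13: the C2' hydroxyl is masked first. 10 is acetylated to (2R)-1-[3,5-bis(benzyloxy)phenyl]-11-[(4S)-2,2-dimethyl-1,3-dioxolan-4-yl]undecan-2-yl acetate F6. Aqueous acetic acid frees (2R,12S)-1-[3,5-bis(benzyloxy)phenyl]-12,13-dihydroxytridecan-2-yl acetate F7. Its primary hydroxyl, now the only competitor to one secondary hydroxyl, is tosylated to (2S,12R)-12-acetoxy-13-[3,5-bis(benzyloxy)phenyl]-2-hydroxytridecyl 4-methylbenzenesulfonate F8. Excess LiAlH4 then removes the sulfonate and the temporary acetate together to give 13.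

Step 10. Attack may go partly to C4 between the two benzyloxy groups, or be sluggish at the hindered position next to the branched chain, so that forcing it costs acetate or benzyl groups.

Fallback, from 14, returning at 18: NBS in MeCN at 0 °C, which strongly favours the position para to an alkoxy group, should give (2R,12R)-1-[3,5-bis(benzyloxy)-2-bromophenyl]tridecane-2,12-diyl diacetate F9. Carbonylation with Pd(OAc)2 and Xantphos under CO with benzyl alcohol and Et3N should give benzyl 2,4-bis(benzyloxy)-6-[(2R,12R)-2,12-diacetoxytridecyl]benzoate F10. Hydrogenolysis over Pd/C removes all three benzyl groups to give 18. This detour also avoids the chlorite oxidation of step 11 and its risk of ring chlorination.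

## Further compounds

F1 | step 3 | 2-(undec-10-en-1-yl)oxirane, racemic | C=CCCCCCCCCCC1CO1
F2 | step 3 | (2S)-tridec-12-ene-1,2-diol | OC[C@@H](O)CCCCCCCCCC=C
F3 | step 3 | (4S)-2,2-dimethyl-4-(undec-10-en-1-yl)-1,3-dioxolane | CC1(C)OC[C@@H](O1)CCCCCCCCCC=C
F4 | step 3 | (4S)-2,2-dimethyl-4-[9-(oxiran-2-yl)nonyl]-1,3-dioxolane, both epimers at the oxirane | CC1(C)OC[C@@H](O1)CCCCCCCCCC1CO1
F0 | step 4 | none | none
F5 | step 5 | (2R)-11-[(4S)-2,2-dimethyl-1,3-dioxolan-4-yl]-1-iodoundecan-2-ol | CC1(C)OC[C@@H](O1)CCCCCCCCC[C@@H](O)CI
F6 | step 7 | (2R)-1-[3,5-bis(benzyloxy)phenyl]-11-[(4S)-2,2-dimethyl-1,3-dioxolan-4-yl]undecan-2-yl acetate | CC1(C)OC[C@@H](O1)CCCCCCCCC[C@@H](OC(C)=O)Cc1cc(OCc2ccccc2)cc(OCc2ccccc2)c1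
F7 | step 7 | (2R,12S)-1-[3,5-bis(benzyloxy)phenyl]-12,13-dihydroxytridecan-2-yl acetate | OC[C@@H](O)CCCCCCCCC[C@@H](OC(C)=O)Cc1cc(OCc2ccccc2)cc(OCc2ccccc2)c1
F8 | step 7 | (2S,12R)-12-acetoxy-13-[3,5-bis(benzyloxy)phenyl]-2-hydroxytridecyl 4-methylbenzenesulfonate | Cc1ccc(cc1)S(=O)(=O)OC[C@@H](O)CCCCCCCCC[C@@H](OC(C)=O)Cc1cc(OCc2ccccc2)cc(OCc2ccccc2)c1
F9 | step 10 | (2R,12R)-1-[3,5-bis(benzyloxy)-2-bromophenyl]tridecane-2,12-diyl diacetate | CC(=O)O[C@H](CCCCCCCCC[C@@H](C)OC(C)=O)Cc1cc(OCc2ccccc2)cc(OCc2ccccc2)c1Br
F10 | step 10 | benzyl 2,4-bis(benzyloxy)-6-[(2R,12R)-2,12-diacetoxytridecyl]benzoate | CC(=O)O[C@H](CCCCCCCCC[C@@H](C)OC(C)=O)Cc1cc(OCc2ccccc2)cc(OCc2ccccc2)c1C(=O)OCc1ccccc1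
A1 | alternative 1 | (R)-11-[6,8-bis(benzyloxy)-1-oxo-1H-isochromen-3-yl]undecan-2-yl acetate | CC(=O)O[C@H](C)CCCCCCCCCc1cc2cc(OCc3ccccc3)cc(OCc3ccccc3)c2c(=O)o1
A2 | alternative 1 | 3,5-bis(benzyloxy)-2-(trimethylsilyl)phenyl trifluoromethanesulfonate | C[Si](C)(C)c1c(OS(=O)(=O)C(F)(F)F)cc(OCc2ccccc2)cc1OCc1ccccc1
A3 | alternative 1 | (R)-tridec-12-yn-2-yl acetate | C#CCCCCCCCCC[C@@H](C)OC(C)=O
A4 | alternative 1 | carbon dioxide | O=C=O
A5 | alternative 2 | benzyl 6-[(2R,12R)-2,12-diacetoxytridecyl]-2,4-dihydroxybenzoate | CC(=O)O[C@H](CCCCCCCCC[C@@H](C)OC(C)=O)Cc1cc(O)cc(O)c1C(=O)OCc1ccccc1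
A6 | alternative 2 | benzyl (5R,15R)-5,15-diacetoxyhexadec-2-ynoate | CC(=O)O[C@H](CCCCCCCCC[C@@H](C)OC(C)=O)CC#CC(=O)OCc1ccccc1
A7 | alternative 2 | 5,5-dimethyl-1,3-bis(trimethylsilyloxy)cyclohexa-1,3-diene | C[Si](C)(C)OC1=CC(O[Si](C)(C)C)=CC(C)(C)C1
A8 | alternative 3 | 5-[(2R,12R)-2,12-bis(tert-butyldimethylsilyloxy)tridecyl]-7-hydroxy-2,2-dimethyl-4H-benzo[d][1,3]dioxin-4-one | CC1(C)OC(=O)c2c(C[C@H](O[Si](C)(C)C(C)(C)C)CCCCCCCCC[C@@H](C)O[Si](C)(C)C(C)(C)C)cc(O)cc2O1
A9 | alternative 3 | 6-[(6R,16R)-6,16-bis(tert-butyldimethylsilyloxy)-2,4-dioxoheptadecyl]-2,2-dimethyl-4H-1,3-dioxin-4-one | CC1(C)OC(=O)C=C(CC(=O)CC(=O)C[C@H](O[Si](C)(C)C(C)(C)C)CCCCCCCCC[C@@H](C)O[Si](C)(C)C(C)(C)C)O1
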